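Ring A is built by inserting an unsubstituted C1–C2 unit between the enolisable C10 of a ring-B ketone and a C3 nitrile that hangs from C5 through the gem-dimethyl carbon C4 (labdane numbering); the step exploits the 1,4 relationship of C10 and C3 in ring A. (S)-Carvone is ring B: its methyl becomes C20, its carbonyl C9, and its isopropenyl stereocentre (C7, later excised) steers all others. In one flask lithiated isobutyronitrile adds to C5, the resulting C10 enolate adds to vinyltriphenylphosphonium bromide (C1–C10) and the ylide closes onto the nitrile (C2–C3), giving the trans-fused 3,9-dione. The C3 ketone then becomes the equatorial bromide, and the C9 enol triflate takes the side chain.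

Key step: step 2

Remark: labdane numbering is used for atom labels throughout (decalin C1–C10, side chain C11–C16, methyls C17 on C8, C18/C19 on C4, C20 on C10); the target is read as the trans-fused decalin with equatorial bromine, (3R,5S,10R,13R) in this numbering.

Step 1
Reactants: 1 (S)-(+)-carvone
Product: 3 (5S)-2,6-dimethyl-5-(prop-1-en-2-yl)cyclohex-2-en-1-one (6-methylcarvone as a mixture of C6 epimers), via lithium dienolate 2 (not isolated)
Conditions: LDA, THF, −78 °C; MeI, −78 → 0 °C
Reagents that add atoms: iodomethane CI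
Why: LDA removes the α′ proton of the enone kinetically (cross-conjugated dienolate 2) and the enolate is methylated by SN2 attack on MeI (enolate alkylation); the new centre, labdane C8, should form mainly trans to the isopropenyl group but becomes sp2 in step 5, so its configuration does not matter.

Step 2
Reactants: 3 6-methylcarvone; 4 isobutyronitrile; 7 vinyltriphenylphosphonium bromide
Product: 10 (3S,4aR,8aR)-2,5,5,8a-tetramethyl-3-(prop-1-en-2-yl)-3,4,4a,7,8,8a-hexahydronaphthalene-1,6(2H,5H)-dione (C2 epimers), via 2-lithioisobutyronitrile 5 (not isolated), via lithium enolate 6 (not isolated), via phosphonium ylide 8 (not isolated), via N-vinyl iminophosphorane 9 (not isolated)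
Conditions: 4, LDA, THF, −78 °C; 3, DMPU, −78 → −20 °C; 7, −20 → 60 °C; then 1 M HCl, rt
Reagents that add atoms: water O
Why: Proposed new method: lithiated nitrile 5 adds 1,4 to enone 3 (C4–C5) and gives the regiodefined enolate 6, which attacks the CH2 terminus of salt 7 through C10 (C1–C10) to give ylide 8; the ylide carbon C2 then adds to the tertiary nitrile carbon C3 (C2–C3) and the adduct collapses through a four-membered P–N ring to iminophosphorane 9, which aqueous acid hydrolyses to the C3 ketone. The closest known reaction types are the Schweizer annulation (enolate plus vinyltriphenylphosphonium bromide, then intramolecular Wittig reaction) and the intermolecular condensation of non-stabilised phosphorus ylides with nitriles to N-vinyl iminophosphoranes that hydrolyse to ketones; the untested element is their union with a nitrile as the internal electrophile. Ring A closes in a 6-exo-dig mode (C2 onto the C≡N carbon, nitrogen outside the ring). C5 is set by axial attack of 5 anti to the C7 isopropenyl group (3,5-trans on the carvone ring), and C10 by attack of enolate 6 on 7 anti to the new pseudo-axial C5 substituent, so the C10 methyl ends cis to that substituent and the ring fusion is trans. The step needs 1,4- over 1,2-addition of 5 (reversible 1,2-addition, DMPU, warming), C-alkylation of the hindered enolate, and ring closure of 8 before proton transfer; the ylide is less basic than a ketone enolate, the nitrile has no α-hydrogen, and no enone remains that could divert the ylide.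

Step 3
Reactants: 10 isopropenyl dione
Product: 11 (4aR,8aR)-2,5,5,8a-tetramethyl-3,4,4a,7,8,8a-hexahydronaphthalene-1,6(2H,5H)-dione (C2 epimers)
Conditions: O3, MeOH, −78 °C; then FeSO4·7H2O, PhSH, −78 °C → rt
Reagents that add atoms: none
Why: Ozone cleaves the only C=C bond to formaldehyde and an α-methoxy hydroperoxide; divalent iron reduces the O–O bond, the alkoxyl radical expels the secondary C7 radical by β-scission and benzenethiol donates a hydrogen atom (Criegee ozonolysis followed by reductive dealkenylation), which erases the C7 centre after it has done its work and forms no new stereocentre.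

Step 4
Reactants: 11 trans-decalin-3,9-dione
Product: 12 (4aS,8aR)-6-bromo-2,5,5,8a-tetramethyl-3,4,4a,5,8,8a-hexahydronaphthalen-1(2H)-one (C2 epimers)
Conditions: P(OPh)3, Br2, CH2Cl2, −60 °C; then Et3N, 11, −60 °C → reflux
Reagents that add atoms: bromine BrBr
Why: Triphenyl phosphite dibromide activates the C3 carbonyl oxygen, bromide adds and triethylamine removes HBr toward C2, the only enolisable side (ketone to alkenyl bromide conversion); the C9 ketone, flanked by quaternary C10 and tertiary C8, should be too hindered to react.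

Step 5
Reactants: 12 alkenyl bromide ketone
Product: 14 (4aS,8aR)-6-bromo-2,5,5,8a-tetramethyl-3,4,4a,5,8,8a-hexahydronaphthalen-1-yl trifluoromethanesulfonate, via potassium enolate 13 (not isolated)
Conditions: KHMDS, THF, −78 → 0 °C; PhNTf2, −78 °C → rt
Reagents that add atoms: N-phenylbis(trifluoromethanesulfonimide) O=S(=O)(N(c1ccccc1)S(=O)(=O)C(F)(F)F)C(F)(F)F
Why: C8–H is the only acidic position next to the C9 ketone, so KHMDS gives one enolate (13) and O-triflation fixes the tetrasubstituted C8=C9 double bond in its final place (enolate triflation), the C8 stereocentre being removed.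

Step 6
Reactants: 14 alkenyl bromide enol triflate
Product: 15 (4aS,6R,8aR)-6-bromo-2,5,5,8a-tetramethyl-3,4,4a,5,6,7,8,8a-octahydronaphthalen-1-yl trifluoromethanesulfonate
Conditions: Co(acac)2, t-BuOOH, Et3SiH, 1,4-cyclohexadiene, n-PrOH, rt
Reagents that add atoms: none
Why: A cobalt hydride formed in situ transfers a hydrogen atom to C2 and the tertiary α-bromo radical at C3 takes hydrogen from 1,4-cyclohexadiene on the ring face opposite the axial methyl groups on C4 and C10, so the new C3–H bond is axial and bromine ends equatorial (3R) (radical hydrogen-atom-transfer hydrogenation of an alkenyl halide); the electron-poor tetrasubstituted enol triflate should not react.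

Step 7
Reactants: 16 (E)-3-methylpent-2-en-4-yn-1-ol
Product: 17 (E)-3-methylpenta-2,4-dien-1-ol
Conditions: H2 (1 atm), Pd/CaCO3 poisoned with Pb(OAc)2 (Lindlar catalyst), quinoline, EtOAc, rt
Reagents that add atoms: none
Why: Semihydrogenation on the lead-poisoned palladium catalyst stops at the alkene (Lindlar reduction) and leaves the E trisubstituted double bond untouched.

Step 8
Reactants: 15 bromo enol triflate; 17 dienol
Product: 19 (2E)-5-[(4aS,6R,8aR)-6-bromo-2,5,5,8a-tetramethyl-3,4,4a,5,6,7,8,8a-octahydronaphthalen-1-yl]-3-methylpent-2-en-1-ol, via alkylborane 18 (not isolated)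
Conditions: 17, 9-BBN-H (2.2 equiv), THF, 0 °C → rt; then 15, PdCl2(dppf), AsPh3, Cs2CO3, DMF/H2O, 50 °C
Reagents that add atoms: none
Why: 9-BBN first caps the hydroxyl group and then adds anti-Markovnikov to the terminal vinyl group only (boron on C11), and the primary alkylborane 18 couples with the enol triflate under zerovalent palladium catalysis (B-alkyl Suzuki–Miyaura coupling), to which the hindered secondary bromide is inert.

Step 9
Reactants: 19 allylic alcohol
Product: 20 [(2R,3R)-3-{2-[(4aS,6R,8aR)-6-bromo-2,5,5,8a-tetramethyl-3,4,4a,5,6,7,8,8a-octahydronaphthalen-1-yl]ethyl}-3-methyloxiran-2-yl]methanol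
Conditions: Ti(OiPr)4, D-(−)-diethyl tartrate, t-BuOOH, 4 Å MS, CH2Cl2, −20 °C
Reagents that add atoms: tert-butyl hydroperoxide CC(C)(C)OO
Why: Sharpless asymmetric epoxidation: the titanium–D-(−)-tartrate catalyst delivers oxygen to one face of the E allylic alcohol and should give the (2R,3R)-epoxide, which fixes C13 under reagent control; the isolated tetrasubstituted alkene is not epoxidised.

Step 10
Reactants: 20 epoxy alcohol
Product: 22 (3R)-5-[(4aS,6R,8aR)-6-bromo-2,5,5,8a-tetramethyl-3,4,4a,5,6,7,8,8a-octahydronaphthalen-1-yl]-3-methylpent-1-en-3-ol (target), via epoxy iodide 21 (not isolated)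
Conditions: PPh3, I2, imidazole, THF, 0 °C; then Zn dust, AcOH, EtOH, rt
Reagents that add atoms: none
Why: Appel-type iodination of the primary alcohol gives epoxy iodide 21, and zinc insertion followed by β-elimination opens the epoxide at C14–O to the vinyl carbinol (reductive opening of a 2,3-epoxy iodide); the C13–O bond is never broken, so C13 keeps its configuration (13R).

Compound list

1 | (S)-(+)-carvone, (5S)-2-methyl-5-(prop-1-en-2-yl)cyclohex-2-en-1-one | O=C1C[C@@H](C(C)=C)CC=C1C | starting material
2 | lithium α′-dienolate of carvone | [Li+].[O-]C1=C[C@@H](C(C)=C)CC=C1C | intermediate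
3 | (5S)-2,6-dimethyl-5-(prop-1-en-2-yl)cyclohex-2-en-1-one (C6 epimers) | O=C1C(C)[C@@H](C(C)=C)CC=C1C | intermediate
4 | isobutyronitrile | CC(C)C#N | starting material
5 | 2-lithio-2-methylpropanenitrile | [Li+].C[C-](C)C#N | intermediate
6 | lithium enolate of the 1,4-adduct (C9–O, C9=C10; CMe2CN on C5 trans to the C7 isopropenyl) | [Li+].[O-]C1=C(C)[C@@H](C(C)(C)C#N)C[C@H](C(C)=C)C1C | intermediate
7 | vinyltriphenylphosphonium bromide | C=C[P+](c1ccccc1)(c1ccccc1)c1ccccc1.[Br-] | starting material
8 | phosphonium ylide (C10 quaternary, CH2–CH=PPh3 chain trans to the C5 cyanoalkyl group) | O=C1C(C)[C@@H](C(C)=C)C[C@H](C(C)(C)C#N)[C@@]1(C)CC=P(c1ccccc1)(c1ccccc1)c1ccccc1 | intermediate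
9 | N-vinyl iminophosphorane (ring A closed, C2=C3–N=PPh3) | O=C1C(C)[C@@H](C(C)=C)C[C@@H]2C(C)(C)C(N=P(c3ccccc3)(c3ccccc3)c3ccccc3)=CC[C@@]12C | intermediate
10 | (3S,4aR,8aR)-2,5,5,8a-tetramethyl-3-(prop-1-en-2-yl)-3,4,4a,7,8,8a-hexahydronaphthalene-1,6(2H,5H)-dione (trans-fused, C2 epimers) | O=C1C(C)[C@@H](C(C)=C)C[C@@H]2C(C)(C)C(=O)CC[C@@]12C | intermediate
11 | (4aR,8aR)-2,5,5,8a-tetramethyl-3,4,4a,7,8,8a-hexahydronaphthalene-1,6(2H,5H)-dione (trans-fused, C2 epimers) | O=C1C(C)CC[C@@H]2C(C)(C)C(=O)CC[C@@]12C | intermediate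
12 | (4aS,8aR)-6-bromo-2,5,5,8a-tetramethyl-3,4,4a,5,8,8a-hexahydronaphthalen-1(2H)-one (C2 epimers) | O=C1C(C)CC[C@@H]2C(C)(C)C(Br)=CC[C@@]12C | intermediate
13 | potassium enolate of 12 (C8=C9) | [K+].[O-]C1=C(C)CC[C@@H]2C(C)(C)C(Br)=CC[C@@]12C | intermediate
14 | (4aS,8aR)-6-bromo-2,5,5,8a-tetramethyl-3,4,4a,5,8,8a-hexahydronaphthalen-1-yl trifluoromethanesulfonate | FC(F)(F)S(=O)(=O)OC1=C(C)CC[C@@H]2C(C)(C)C(Br)=CC[C@@]12C | intermediate
15 | (4aS,6R,8aR)-6-bromo-2,5,5,8a-tetramethyl-3,4,4a,5,6,7,8,8a-octahydronaphthalen-1-yl trifluoromethanesulfonate (equatorial bromide) | FC(F)(F)S(=O)(=O)OC1=C(C)CC[C@@H]2C(C)(C)[C@H](Br)CC[C@@]12C | intermediate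
16 | (E)-3-methylpent-2-en-4-yn-1-ol | OC/C=C(\C)C#C | starting material
17 | (E)-3-methylpenta-2,4-dien-1-ol | OC/C=C(\C)C=C | intermediate
18 | B-alkyl-9-BBN of 17 (boron on the terminal carbon, hydroxyl as its 9-BBN borinate) | C(/C=C(\C)CCB1C2CCCC1CCC2)OB1C2CCCC1CCC2 | intermediate
19 | (2E)-5-[(4aS,6R,8aR)-6-bromo-2,5,5,8a-tetramethyl-3,4,4a,5,6,7,8,8a-octahydronaphthalen-1-yl]-3-methylpent-2-en-1-ol | OC/C=C(\C)CCC1=C(C)CC[C@@H]2C(C)(C)[C@H](Br)CC[C@@]12C | intermediate
20 | [(2R,3R)-3-{2-[(4aS,6R,8aR)-6-bromo-2,5,5,8a-tetramethyl-3,4,4a,5,6,7,8,8a-octahydronaphthalen-1-yl]ethyl}-3-methyloxiran-2-yl]methanol | OC[C@H]1O[C@]1(C)CCC1=C(C)CC[C@@H]2C(C)(C)[C@H](Br)CC[C@@]12C | intermediate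
21 | (2S,3R)-2-(iodomethyl)-3-methyl-3-{2-[(4aS,6R,8aR)-6-bromo-2,5,5,8a-tetramethyl-3,4,4a,5,6,7,8,8a-octahydronaphthalen-1-yl]ethyl}oxirane | IC[C@H]1O[C@]1(C)CCC1=C(C)CC[C@@H]2C(C)(C)[C@H](Br)CC[C@@]12C | intermediate
22 | (3R)-5-[(4aS,6R,8aR)-6-bromo-2,5,5,8a-tetramethyl-3,4,4a,5,6,7,8,8a-octahydronaphthalen-1-yl]-3-methylpent-1-en-3-ol | C=C[C@](C)(O)CCC1=C(C)CC[C@@H]2C(C)(C)[C@H](Br)CC[C@@]12C | target

Total step count: 10. Longest linear sequence: 9 steps (steps 1–6 and 8–10 from (S)-carvone; step 7 prepares the side-chain dienol).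

Steps most likely to fail

Step 2 (proposed new method). The nitrile anion may add 1,2 or act as a base toward the tertiary α′ hydrogen instead of adding 1,4. The crowded tetrasubstituted enolate may add too slowly to the phosphonium salt. The ylide may be quenched by proton transfer, or may fail to attack the hindered nitrile. The fallback uses known sulfone chemistry and sets out from 3. The same conjugate addition is quenched with TMSCl to give the silyl enol ether F1. KOt-Bu releases the potassium enolate, which undergoes Michael addition to phenyl vinyl sulfone to give the keto sulfone F2 (not isolated). LDA added to the same flask closes ring A by Thorpe–Ziegler-type addition of the α-sulfonyl carbanion to the nitrile and gives the cyclic β-enamino sulfone F3. Aqueous HCl hydrolyses F3 to the β-keto sulfone F4, and SmI2 (THF/MeOH) removes the sulfonyl group, which returns the route to dione 10.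

Step 6. Hydrogen may be delivered to the C3 radical from the wrong face, which would give the axial bromide, or the C–Br bond may be lost by over-reduction. The fallback replaces the radical hydrogenation by an SN2 inversion and sets out from dione 11. LiBH(s-Bu)3 (1 equiv, −78 °C) reduces the less hindered C3 ketone from the equatorial side to the axial hydroxy ketone F5. CBr4/PPh3 (Appel reaction, inversion) gives the equatorial bromo ketone F6. KHMDS/PhNTf2 then forms the C9 enol triflate and the route comes back at 15. The risk of this fallback is elimination or methyl migration at the neopentylic centre.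

Step 4. The bromoolefination may be slow at the hindered C3 carbonyl or may also touch the C9 ketone. The fallback uses enolate chemistry and sets out from dione 11. KHMDS (1 equiv, −78 °C) deprotonates the unhindered C2 methylene in preference to the tertiary C8–H, and PhNTf2 gives the C3 enol triflate F7. Palladium-catalysed triflate-to-bromide exchange (Pd2(dba)3, t-BuBrettPhos, KBr, toluene, 100 °C) returns the route to 12.

Further compounds

F1 | step 2 | trimethylsilyl enol ether of the 1,4-adduct (C9–OTMS, C9=C10) | C[Si](C)(C)OC1=C(C)[C@@H](C(C)(C)C#N)C[C@H](C(C)=C)C1C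
F2 | step 2 | keto sulfone, C10 bearing CH2CH2SO2Ph trans to the C5 cyanoalkyl group | O=C1C(C)[C@@H](C(C)=C)C[C@H](C(C)(C)C#N)[C@@]1(C)CCS(=O)(=O)c1ccccc1
F3 | step 2 | cyclic β-enamino sulfone (3-amino-2-phenylsulfonyl-Δ2, ring A closed) | O=C1C(C)[C@@H](C(C)=C)C[C@@H]2C(C)(C)C(N)=C(S(=O)(=O)c3ccccc3)C[C@@]12C
F4 | step 2 | β-keto sulfone (3-oxo-2-phenylsulfonyl) | O=C1C(C)[C@@H](C(C)=C)C[C@@H]2C(C)(C)C(=O)C(S(=O)(=O)c3ccccc3)C[C@@]12C
F5 | step 6 | (4aR,6S,8aR)-6-hydroxy-2,5,5,8a-tetramethyloctahydronaphthalen-1(2H)-one (axial alcohol) | O=C1C(C)CC[C@@H]2C(C)(C)[C@@H](O)CC[C@@]12C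
F6 | step 6 | (4aS,6R,8aR)-6-bromo-2,5,5,8a-tetramethyloctahydronaphthalen-1(2H)-one (equatorial bromide) | O=C1C(C)CC[C@@H]2C(C)(C)[C@H](Br)CC[C@@]12C
F7 | step 4 | (4aR,8aR)-2,5,5,8a-tetramethyl-1-oxo-1,2,3,4,4a,5,8,8a-octahydronaphthalen-6-yl trifluoromethanesulfonate | O=C1C(C)CC[C@@H]2C(C)(C)C(OS(=O)(=O)C(F)(F)F)=CC[C@@]12C
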